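| flask | L | D | remark | time |
|---|---|---|---|---|
| west | 0.050 M | 0.12 M | run made earlier |  |
| flask | 0.10 M | 0.120 M |  | 1.5 h |
west run (percent of the L charged)

| time / min | L / % | G / % |
|---|---|---|
| 1.33 | 98.2 | 1.0 |
| 3.00 | 97.9 | 1.1 |
| 8.00 | 96.5 | 4.4 |
| 20.0 | 91.4 | 7.9 |

(readings scatter by 0.5 percentage points)
- what was read earlier has a scatter of 0.5 percentage points, one standard deviation
* L at 1.5 h, in percent of the L charged
* G at 1.5 h, in percent of the L charged
* E at 1.5 h, in percent of the L charged

In a one-step world, L + D → G, each bit of L faces the same risk from D, whatever L's charge. The west run's last reading gives 0.0899 of what I call the dose, minus the logarithm of the fraction of L left. It is the rate constant times D, summed over time, so a dose can be compared between flasks.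

One side of our dispute adds a second step to that world, G + D → E, and lets D be used up by these two steps, and the west run's readings seem to agree with a steady rate: the mean dose per minute is 0.00445 min⁻¹ up to 8.00 min and 0.00449 min⁻¹ up to 20.0 min. With “the second-order integrated form”, the forecast says L 72%, G 26% and E 2%.

I hold that D may be dying on its own, which no reading shows directly. My hint from the west run is weak, given the scatter, and the middle reading does not share it: 0.00707 min⁻¹ over the opening 3.00 min, then 0.00404 min⁻¹ up to 20.0 min. Taken as an exponential fall between the middles of those windows, this gives D a lifetime of 17.9 min. The dose then levels off at 0.133 by 1.5 h, so I say L 87.5%, with G a little under 12.5%.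

The flask gave L 82.3%, G 13.8% and E 1.90%, so L fell between the forecast and my number.

    L + G → Q (k = 2.20 × 10⁻⁴ L mol⁻¹ s⁻¹)
    D → Z (k = 3.89 × 10⁻⁴ s⁻¹)
    L + D → G (k = 7.76 × 10⁻⁴ L mol⁻¹ s⁻¹)
    D + G → E (k = 0.00104 L mol⁻¹ s⁻¹)

The flask's dose was 0.195, twice the west run's, over 4.50 times its time, and 8.0% of its D remained. The steady-rate view holds early: at 0.150 h, shorter than D's half-life of 0.49 h by D → Z alone, the west rate gives L 96.0%, and the flask held 95.6%. Carrying this flask's dose unchanged to a neighbour charged with 0.040 M of L reckons L at 82.3%. That neighbour held 81.6%, a dose 2.26 times the west run's, with G at 15.3%.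

Readings and results stem from a simulated flask on assumed constants; noise was put on by code.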